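A margin of 10.0% separates the reagent charge of noon from one reagent per substrate. This spare reagent, equivalents minus one in percent of the substrate charged, is what double product minus substrate must equal once a flask's reagent is used up, side product aside: a double product holds one reagent more than a single product or its isomer, and a substrate left over holds one less.

in all of them: substrate 0.069 M
- west: reagent 1.2 equiv; run made earlier
- south: reagent 2.3 equiv; run made earlier
- noon: reagent 1.10 equiv; time 2.0 min
- summer: reagent 1.70 equiv; time 2.0 min

| run | time / s | isomer of the product / % | single product / % | side product / % | double product / % | substrate / % |
|---|---|---|---|---|---|---|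
| west | 10.0 | 4 | 53 | 2 | 9 | 34 |
| west | 25.0 | 6 | 52 | 0 | 19 | 20 |
| west | 40.0 | 15 | 52 | 2 | 23 | 11 |
| west | 60.0 | 18 | 46 | 3 | 25 | 8 |
| west | 90.0 | 22 | 43 | 3 | 25 | 9 |
| west | 120 | 21 | 42 | 0 | 26 | 8 |
| south | 20.0 | 7 | 41 | 2 | 46 | 2 |
| south | 40.0 | 11 | 23 | 2 | 63 | 0 |
| south | 60.0 | 9 | 18 | 0 | 74 | 0 |
| south | 80.0 | 11 | 14 | 2 | 77 | 0 |
| south | 90.0 | 12 | 13 | 0 | 75 | 0 |
| south | 120 | 9 | 11 | 2 | 81 | 0 |

(readings scatter by 1.5 percentage points)

* which of these there is most of at the end, counted by the substrate in it, noon (isomer of the product / substrate / double product / single product / side product)
* which of these there is most of at the end, counted by the substrate in it, summer (isomer of the product / substrate / double product / single product / side product)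
* how much there is at the end of the one of these that leads, in percent of the substrate charged: noon
* how much there is at the end of the one of these that leads, in percent of the substrate charged: summer

- a species is counted by the substrate in it: one side product counts as two
- the numbers in the tables scatter with a standard deviation of 1.5 percentage points

The concentration is the same in every flask, 0.069 M, so the runs need no correction for it. For noon the time needs little care: in west, the run nearest to noon in reagent, single product reads 43% at 90.0 s and 42% at 120 s. The reagent charge has to be known well, for at 120 s single product reads 42% in west and 11% in south. The split between single product and isomer matters too, and west reads it as 2.00 to one.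

West at 120 s counts 115% of reagent used against 120% charged, with substrate still reading 8%, so reagent is the limiting reagent there, and double minus substrate reads 18 points against a spare of 20.0%. South, with 182% used of 230%, reads 81 points against 130%, so the rule needs the reagent used up.

For noon, the reckoning here keeps west's substrate plus double at 34.0%. That leaves 66.0% to split, or 44.0% of single product. For summer, interpolating double product between west and south gives 51.0%.

The forecast says single product at 46% for noon and double product at 60% for summer, noting that “Double minus substrate tracks the excess reagent”. Both its figures stand higher than those reckoned here.

Noon ends with single product leading at 43.4%, and summer with double product at 55.6%.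

    substrate + reagent → single product (k = 2.20 M⁻¹ s⁻¹)
    reagent + single product ⇌ double product (K = 310 M⁻¹, k = 0.580 M⁻¹ s⁻¹)
    single product ⇌ isomer of the product (K = 0.610, k = 0.00920 s⁻¹)
    substrate + single product → side product (k = 0.0170 M⁻¹ s⁻¹)

Double and single product would stand equal in summer at a factor of 0.828 on its reagent. In noon, with 1.31% of the reagent free, double minus substrate is 9.7 points against the spare of 10.0%. A flask like summer charged with 0.420 equiv falls short of one reagent per substrate by 58.0%, and with 0.0979% of its reagent free it ends with substrate exceeding double product by 56 points.

The readings stem from a simulated flask with made-up constants; the scatter is artificial.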